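**Assumption:** the SMILES is taken literally. It describes a heterodimer with one (S)- and one (R)-acetoxybutyl arm on a C2-type core, in which each ring CHBr bromine is trans to the lactone oxygen on the neighbouring spiro carbon.

## Retrosynthetic overview

1. The target is the anti head-to-head cyclobutane dimer of one (R)- and one (S)-acetoxyfimbrolide unit. Its Br-trans-to-O relationship is what an anti bromolactonisation gives; diradical closure of the (Z)-monomer photodimer is expected to give the opposite (Br cis to O).
2. Last disconnection: both spiro C–O lactone bonds. They are cut and re-formed by carboxylate opening of bromonium ions, which inverts both spiro centres of the spiro-epimeric photodimer.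
3. Cyclobutane: intramolecular sensitised [2+2] of two (Z)-ylidene butenolides held by an L-tartrate strap. The strap turns R/S pairing and core helicity into diastereomer separations; it is then exchanged for two acetates.
4. Monomer: butenolide by oxidative cyclodehydration (lactone C–O) of dibrominated 2-butyllevulinic acid; carbinol oxygen by allylic bromination and solvolysis.
5. Ring order: two butenolides, then the cyclobutane, then both butenolide C–O bonds re-closed in the last step.

## Route

Step 1
Reactants: 1 ethyl 3-oxobutanoate; 2 ethyl 2-bromohexanoate (racemic)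
Product: 3 diethyl 2-acetyl-3-butylbutanedioate (diastereomer mixture)
Conditions: NaOEt, EtOH, reflux
Reagents that add atoms: none
Why: acetoacetic ester alkylation (SN2 of the sodium enolate on the α-bromo ester); the stereocentres formed are destroyed later.

Step 2
Reactants: 3 diethyl 2-acetyl-3-butylbutanedioate
Product: 4 2-butyl-4-oxopentanoic acid (racemic)
Conditions: 6 M HCl, reflux
Reagents that add atoms: water (O)
Why: ester hydrolysis followed by β-keto acid decarboxylation; the remaining stereocentre is removed in step 3.

Step 3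
Reactants: 4 2-butyl-4-oxopentanoic acid
Product: 6 (5Z)-4-bromo-5-(bromomethylene)-3-butylfuran-2(5H)-one, via dibromo keto acid 5 (not isolated)
Conditions: Br2 (2.1 equiv), CHCl3, 0 °C to rt; then 98% H2SO4, 110 °C, 20 min
Reagents that add atoms: bromine (BrBr)
Why: ketone α-bromination on both sides, then acid-mediated enol-lactonisation and oxidative dehydration (lactone C–O bond formed, H2SO4 also the oxidant), giving the thermodynamically preferred (Z)-bromomethylene butenolide; no stereocentre.

Step 4
Reactants: 6 (5Z)-4-bromo-5-(bromomethylene)-3-butylfuran-2(5H)-one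
Product: 7 (5Z)-4-bromo-3-(1-bromobutyl)-5-(bromomethylene)furan-2(5H)-one (racemic)
Conditions: NBS, (PhCO2)2 (cat.), PhCF3, reflux, visible light
Reagents that add atoms: N-bromosuccinimide (O=C1CCC(=O)N1Br)
Why: Wohl–Ziegler allylic bromination at the only allylic C–H position (C-1' of the butyl chain); the racemic centre is sorted in step 6.

Step 5
Reactants: 7 (5Z)-4-bromo-3-(1-bromobutyl)-5-(bromomethylene)furan-2(5H)-one
Product: 8 (5Z)-4-bromo-5-(bromomethylene)-3-(1-hydroxybutyl)furan-2(5H)-one (racemic)
Conditions: AgOSO2CF3, acetone–H2O 9:1, rt, dark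
Reagents that add atoms: water (O)
Why: silver-assisted SN1 solvolysis of the allylic bromide (C–O bond formation); racemic carbinol.

Step 6
Reactants: 8 racemic hydroxy butenolide (2 equiv); 9 (3R,4R)-2,5-dioxooxolane-3,4-diyl diacetate (O,O'-diacetyl-L-tartaric anhydride)
Product: 11 (2R,3R)-2,3-diacetoxybutanedioate diester carrying one (1R)- plus one (1S)-configured unit of 8, via hemitartrate 10 (not isolated)
Conditions: 9 (0.5 equiv), pyridine, CH2Cl2, 40 °C; then DIC, DMAP (cat.), 0 °C to rt; SiO2 chromatography
Reagents that add atoms: none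
Why: anhydride opening then Steglich esterification (two C–O bonds); no stereocentre is created, but the chiral C2-symmetric strap makes the R/S, R/R and S/S diesters diastereomers (statistical 2:1:1), so the isolated C1-symmetric diester carries exactly one (R)- and one (S)-carbinol.

Step 7
Reactants: 11 mixed (R)/(S) tartrate diester
Product: 12 tartrate-strapped anti head-to-head cycloadduct (spiro carbons R,R; CHBr carbons R,R; each ring Br cis to the neighbouring lactone O)
Conditions: thioxanthen-9-one (10 mol %), 405 nm LEDs, degassed CH2Cl2 (2 mM), −20 °C; SiO2 chromatography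
Reagents that add atoms: none
Why: triplet-sensitised intramolecular [2+2] photocycloaddition: the first bond joins the two CHBr carbons to give the doubly oxyallyl-stabilised 1,4-diradical (head-to-head, as in anemonin formation), which closes anti with each Br away from the neighbouring C(Br)= arm, while the L-tartrate strap makes the two helical senses diastereomeric so that 12 is isolated pure.

Step 8
Reactants: 12 strapped cycloadduct
Product: 14 diacetate of the cycloadduct (spiro carbons R,R; CHBr carbons R,R; carbinols S and R), via diol 13 (not isolated)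
Conditions: HCl (1.25 M in MeOH), 40 °C; aqueous wash; then Ac2O, pyridine, DMAP (cat.), CH2Cl2, 0 °C to rt
Reagents that add atoms: acetic anhydride (CC(=O)OC(C)=O)
Why: acid-catalysed transesterification removes the strap by acyl–O cleavage (carbinol configurations retained; the tert-alkyl lactones with Br syn to the C–O bond are inert), then standard acetylation; no stereocentre changes.

Step 9
Reactants: 14 spiro-epimeric diacetate
Product: 16 target (spiro carbons S,S; CHBr carbons R,R; carbinols S and R), via tetrabromide bis(trimethylsilyl) ester 15 (not isolated)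
Conditions: Me3SiBr (5 equiv), ZnBr2 (10 mol %), CH2Cl2, 0 °C to rt; evaporate; then Ag2CO3 (1.2 equiv), MeCN, −20 to 0 °C, dark
Reagents that add atoms: none
Why: Proposed new method: stereoinvertive double translactonisation through bromonium ions – Me3SiBr/ZnBr2 cleaves each tert-alkyl lactone C–O bond to a cation that is bridged by the neighbouring ring bromine and captured by bromide, and Ag2CO3 then removes that tertiary bromide so the same bromonium ion is opened intramolecularly by the carboxylate anti to the bridging bromine, which forces each new spiro C–O bond trans to the adjacent C–Br (both spiro centres inverted, CHBr and carbinol centres untouched, no re-ionisation under the non-acidic silver conditions); closest known reactions are silyl halide opening of tert-alkyl esters and lactones to halo acids and bromolactonisation or silver-assisted lactonisation of bromo acids with neighbouring-bromine participation.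

## Compound list

1 | ethyl 3-oxobutanoate (ethyl acetoacetate) | CCOC(=O)CC(C)=O | starting material
2 | ethyl 2-bromohexanoate (racemic) | CCCCC(Br)C(=O)OCC | starting material
3 | diethyl 2-acetyl-3-butylbutanedioate (diastereomer mixture) | CCCCC(C(=O)OCC)C(C(C)=O)C(=O)OCC | intermediate
4 | 2-butyl-4-oxopentanoic acid (racemic) | CCCCC(CC(C)=O)C(=O)O | intermediate
5 | 3,5-dibromo-2-butyl-4-oxopentanoic acid (diastereomer mixture) | CCCCC(C(Br)C(=O)CBr)C(=O)O | intermediate
6 | (5Z)-4-bromo-5-(bromomethylene)-3-butylfuran-2(5H)-one | CCCCC1=C(Br)/C(=C/Br)OC1=O | intermediate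
7 | (5Z)-4-bromo-3-(1-bromobutyl)-5-(bromomethylene)furan-2(5H)-one (racemic) | CCCC(Br)C1=C(Br)/C(=C/Br)OC1=O | intermediate
8 | (5Z)-4-bromo-5-(bromomethylene)-3-(1-hydroxybutyl)furan-2(5H)-one (racemic) | CCCC(O)C1=C(Br)/C(=C/Br)OC1=O | intermediate
9 | (3R,4R)-2,5-dioxooxolane-3,4-diyl diacetate (O,O'-diacetyl-L-tartaric anhydride) | O=C1OC(=O)[C@H](OC(C)=O)[C@H]1OC(C)=O | starting material
10 | (2R,3R)-2,3-diacetoxy-4-{1-[(5Z)-4-bromo-5-(bromomethylene)-2-oxo-2,5-dihydrofuran-3-yl]butoxy}-4-oxobutanoic acid, both carbinol epimers | CCCC(OC(=O)[C@H](OC(C)=O)[C@@H](OC(C)=O)C(=O)O)C1=C(Br)/C(=C/Br)OC1=O | intermediate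
11 | 1-{(1R)-1-[(5Z)-4-bromo-5-(bromomethylene)-2-oxo-2,5-dihydrofuran-3-yl]butyl} 4-{(1S)-1-[(5Z)-4-bromo-5-(bromomethylene)-2-oxo-2,5-dihydrofuran-3-yl]butyl} (2R,3R)-2,3-diacetoxybutanedioate | CCC[C@H](OC(=O)[C@H](OC(C)=O)[C@@H](OC(C)=O)C(=O)O[C@H](CCC)C1=C(Br)/C(=C/Br)OC1=O)C2=C(Br)/C(=C/Br)OC2=O | intermediate
12 | (5R,6R,11R,12R)-4,10,11,12-tetrabromo-1,7-dioxadispiro[4.0.4.2]dodeca-3,9-diene-2,8-dione whose 3- and 9-CH(propyl)O groups, (1S) and (1R), are bridged by the (2R,3R)-2,3-diacetoxybutanedioyl strap; anti head-to-head, each ring Br cis to the lactone O on the neighbouring spiro carbon | CCC[C@H](OC(=O)[C@H](OC(C)=O)[C@@H](OC(C)=O)C(=O)O4)C1=C(Br)[C@]2(OC1=O)[C@@H](Br)[C@H](Br)[C@]23OC(=O)C([C@H]4CCC)=C3Br | intermediate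
13 | (5R,6R,11R,12R)-4,10,11,12-tetrabromo-3-[(1S)-1-hydroxybutyl]-9-[(1R)-1-hydroxybutyl]-1,7-dioxadispiro[4.0.4.2]dodeca-3,9-diene-2,8-dione | CCC[C@H](O)C1=C(Br)[C@]2(OC1=O)[C@@H](Br)[C@H](Br)[C@]21OC(=O)C([C@@H](CCC)O)=C1Br | intermediate
14 | diacetate of 13: (5R,6R,11R,12R) core, one (1S)- and one (1R)-1-acetoxybutyl arm, each ring Br cis to the neighbouring lactone O | CCC[C@H](OC(C)=O)C1=C(Br)[C@]2(OC1=O)[C@@H](Br)[C@H](Br)[C@]21OC(=O)C([C@@H](CCC)OC(C)=O)=C1Br | intermediate
15 | bis(trimethylsilyl) ester of the ring-opened diacid: 1,2,3,4-tetrabromocyclobutane whose C-1 and C-2 each carry a 1-bromo-2-carboxy-3-acetoxyhex-1-enyl arm (carboxyl cis to the ring carbon; carbinols S and R); each tertiary C–Br anti to the neighbouring secondary C–Br, secondary bromines trans | CCC[C@H](OC(C)=O)/C(C(=O)O[Si](C)(C)C)=C(\Br)[C@@]1(Br)[C@@H](Br)[C@H](Br)[C@]1(Br)/C(Br)=C(\C(=O)O[Si](C)(C)C)[C@@H](CCC)OC(C)=O | intermediate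
16 | (5S,6S,11R,12R)-4,10,11,12-tetrabromo-2,8-dioxo-1,7-dioxadispiro[4.0.4.2]dodeca-3,9-diene-3,9-diyl core with one (1S)- and one (1R)-1-acetoxybutyl arm; each ring Br trans to the neighbouring lactone O (CNP0266230.1) | CCC[C@H](OC(C)=O)C1=C(Br)[C@@]2(OC1=O)[C@@H](Br)[C@H](Br)[C@@]21OC(=O)C([C@@H](CCC)OC(C)=O)=C1Br | target

## Step count and risks

Total steps: 9. Longest linear sequence: 9.

Three steps most likely to fail:

**Step 9 (the proposed new step).** The silyl bromide may ionise the deactivated spiro C–O bonds too slowly. The allylic-type acetoxy carbinols may ionise in competition and scramble. Bromide may open a bromonium ion at the CHBr carbon, which erodes the trans-dibromide. Fallback with known reactions, from 14: 33% HBr in AcOH at 0–20 °C opens both lactones (classical cleavage of a tert-alkyl lactone to a bromo acid) to the bis(tertiary bromide) diacid F1, which is isolated by precipitation with water. F1 is then closed in a separate operation with AgOAc in dry MeCN at 0 °C (silver-assisted lactonisation of a bromo acid with neighbouring-bromine participation). This returns to the route at 16.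

**Step 7.** The sense and level of induction by the tartrate strap, and the cis/trans ratio at the two CHBr carbons, cannot be predicted. Loss of bromine atoms from the diradical is also possible. Fallback from 8: acetylation (Ac2O, pyridine) gives racemic (5Z)-acetoxyfimbrolide F2. F2 is dimerised intermolecularly (thioxanthen-9-one, 405 nm, 0.5 M in CH2Cl2). The C1-symmetric anti head-to-head heterodimer (14 together with its enantiomer) is separated from the two C2-symmetric homodimers and resolved by preparative chiral HPLC. This returns to the route at 14.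

**Step 6.** The hindered carbinol may acylate sluggishly, the yield is capped at 50% by statistics, and the three diastereomeric diesters must be separable. Fallback from 8: lipase-catalysed kinetic resolution (immobilised Candida antarctica lipase B, vinyl acetate, MTBE, 30 °C) gives the (S)-alcohol F3 and the (R)-acetate F4. F4 is deacetylated with the same lipase and n-butanol to the (R)-alcohol F5. F3 opens 9 (pyridine, CH2Cl2) to the (S)-hemitartrate F6, and F6 is coupled with F5 (DIC, DMAP). This returns to the route at 11 without the statistical loss.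

## Further compounds

F1 | step 9 | ring-opened bis(tertiary bromide) diacid (free-acid form of 15) | CCC[C@H](OC(C)=O)/C(C(=O)O)=C(\Br)[C@@]1(Br)[C@@H](Br)[C@H](Br)[C@]1(Br)/C(Br)=C(\C(=O)O)[C@@H](CCC)OC(C)=O
F2 | step 7 | (5Z)-3-(1-acetoxybutyl)-4-bromo-5-(bromomethylene)furan-2(5H)-one (racemic) | CCCC(OC(C)=O)C1=C(Br)/C(=C/Br)OC1=O
F3 | step 6 | (5Z)-4-bromo-5-(bromomethylene)-3-[(1S)-1-hydroxybutyl]furan-2(5H)-one | CCC[C@H](O)C1=C(Br)/C(=C/Br)OC1=O
F4 | step 6 | (5Z)-3-[(1R)-1-acetoxybutyl]-4-bromo-5-(bromomethylene)furan-2(5H)-one | CCC[C@@H](OC(C)=O)C1=C(Br)/C(=C/Br)OC1=O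
F5 | step 6 | (5Z)-4-bromo-5-(bromomethylene)-3-[(1R)-1-hydroxybutyl]furan-2(5H)-one | CCC[C@@H](O)C1=C(Br)/C(=C/Br)OC1=O
F6 | step 6 | (2R,3R)-2,3-diacetoxy-4-{(1S)-1-[(5Z)-4-bromo-5-(bromomethylene)-2-oxo-2,5-dihydrofuran-3-yl]butoxy}-4-oxobutanoic acid | CCC[C@H](OC(=O)[C@H](OC(C)=O)[C@@H](OC(C)=O)C(=O)O)C1=C(Br)/C(=C/Br)OC1=O
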